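## Retrosynthetic overview

1. Prenyl C(sp2)–C(sp3) bond: target ⇐ 2-chloro-5-methoxy-3,6-di(indol-3-yl)benzoquinone + prenyltributylstannane (Stille coupling).
2. Key disconnection, the quinone C–OMe bond: ⇐ symmetric 2,5-dichloro-3,6-di(indol-3-yl)benzoquinone + methanol (desymmetrising, nucleophile-catalysed vinylogous acyl substitution).
3. Two quinone–indole C–C bonds, formed one after the other: ⇐ 2,5-dichloro-1,4-benzoquinone + indole, then a second indole (acid-promoted conjugate addition and reoxidation each time; the two chlorines force the para pattern).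
4. Rings: none is built. The quinone ring and both indole rings are bought intact and substituted in the order indolyl, indolyl, OMe, prenyl.

Assumption: the target has no stereocentre and no stereogenic double bond (the prenyl olefin ends in two methyl groups), so it is achiral and no stereocontrol is needed.

## Route

Step 1
Reactants: 1 2,5-dichloro-1,4-benzoquinone; 2 1H-indole
Product: 4 2,5-dichloro-3-(1H-indol-3-yl)-1,4-benzoquinone, via monoindolyl hydroquinone 3 (not isolated)
Conditions: 1 (1.2 equiv), 2 (1.0 equiv), H2SO4 (cat.), AcOH/THF, 23 °C; then DDQ (1.0 equiv), 23 °C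
Reagents that add atoms: none
Why: Acid-promoted conjugate (Michael-type Friedel–Crafts) addition of indole C-3 to a free C–H position of the dichloroquinone gives hydroquinone 3, which no longer accepts a nucleophile, and DDQ dehydrogenation then returns the quinone oxidation level; the slight excess of 1 keeps the reaction at the mono-adduct.

Step 2
Reactants: 4 2,5-dichloro-3-(1H-indol-3-yl)-1,4-benzoquinone; 2 1H-indole
Product: 6 2,5-dichloro-3,6-di(1H-indol-3-yl)-1,4-benzoquinone, via bisindolyl hydroquinone 5 (not isolated)
Conditions: 2 (1.2 equiv), H2SO4 (cat.), AcOH, 23 °C; then DDQ (1.0 equiv), THF, 23 °C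
Reagents that add atoms: none
Why: A second acid-promoted conjugate (Michael-type Friedel–Crafts) addition of indole C-3 can only go to the one remaining C–H position of 4, which lies para to the first indolyl group because the chlorines block C-2 and C-5, and DDQ dehydrogenation of hydroquinone 5 gives the symmetric quinone.

Step 3
Reactants: 6 2,5-dichloro-3,6-di(1H-indol-3-yl)-1,4-benzoquinone
Product: 8 2-chloro-5-methoxy-3,6-di(1H-indol-3-yl)-1,4-benzoquinone, via quinonylpyridinium chloride 7 (not isolated)
Conditions: MeOH (1.5 equiv), DMAP (10 mol%), finely ground K2CO3 (1.2 equiv), MeCN, 0 to 23 °C, stopped when 6 is consumed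
Reagents that add atoms: methanol (CO)
Why: Proposed new method: each C–Cl of 6 is a vinylogous acyl chloride, so DMAP should add at the chlorine-bearing carbon and expel chloride to give cation 7, which is far more electrophilic than 6 or 8, is captured by neutral methanol to form the key C–O bond, and releases DMAP (regenerated from its hydrochloride by solid K2CO3, which is too weak and too insoluble in MeCN to supply free methoxide); mono-selectivity is expected because 7 resists a second DMAP addition on charge grounds, because the methoxy group of 8 is a stronger π-donor than chlorine and raises the quinone LUMO so that the weak neutral catalyst adds to 8 more slowly than to 6, and because methanol is kept near stoichiometric; the closest known reaction types are DMAP-catalysed acyl transfer to alcohols (Steglich-type) and amine-catalysed SNAr alkoxylation of chloro-azines.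

Step 4
Reactants: 8 2-chloro-5-methoxy-3,6-di(1H-indol-3-yl)-1,4-benzoquinone; 9 tributyl(3-methylbut-2-en-1-yl)stannane
Product: 10 2-methoxy-3,6-di(1H-indol-3-yl)-5-(3-methylbut-2-en-1-yl)-1,4-benzoquinone
Conditions: 9 (1.3 equiv), Pd(PPh3)4 (5 mol%), CuI (10 mol%), 1,4-dioxane, 80 °C, dark
Reagents that add atoms: none
Why: Stille cross-coupling, known for haloquinones and for prenylstannanes: zerovalent palladium inserts into the remaining vinylogous acyl chloride C–Cl bond, the prenyl group transfers from tin in preference to butyl, and reductive elimination at the unhindered CH2 terminus gives the linear prenyl quinone under neutral conditions that leave the indole N–H groups and the methoxyquinone untouched.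

## Compound list

1 | 2,5-dichloro-1,4-benzoquinone | O=C1C=C(Cl)C(=O)C=C1Cl | starting material
2 | 1H-indole | c1ccc2[nH]ccc2c1 | starting material
3 | 2,5-dichloro-3-(1H-indol-3-yl)benzene-1,4-diol | Oc1cc(Cl)c(O)c(-c2c[nH]c3ccccc23)c1Cl | intermediate
4 | 2,5-dichloro-3-(1H-indol-3-yl)-1,4-benzoquinone | O=C1C=C(Cl)C(=O)C(c2c[nH]c3ccccc23)=C1Cl | intermediate
5 | 2,5-dichloro-3,6-di(1H-indol-3-yl)benzene-1,4-diol | Oc1c(Cl)c(-c2c[nH]c3ccccc23)c(O)c(Cl)c1-c1c[nH]c2ccccc12 | intermediate
6 | 2,5-dichloro-3,6-di(1H-indol-3-yl)-1,4-benzoquinone | O=C1C(Cl)=C(c2c[nH]c3ccccc23)C(=O)C(Cl)=C1c1c[nH]c2ccccc12 | intermediate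
7 | 1-[4-chloro-2,5-di(1H-indol-3-yl)-3,6-dioxocyclohexa-1,4-dien-1-yl]-4-(dimethylamino)pyridinium chloride | CN(C)c1cc[n+](cc1)C1=C(c2c[nH]c3ccccc23)C(=O)C(Cl)=C(c2c[nH]c3ccccc23)C1=O.[Cl-] | intermediate
8 | 2-chloro-5-methoxy-3,6-di(1H-indol-3-yl)-1,4-benzoquinone | COC1=C(c2c[nH]c3ccccc23)C(=O)C(Cl)=C(c2c[nH]c3ccccc23)C1=O | intermediate
9 | tributyl(3-methylbut-2-en-1-yl)stannane | CCCC[Sn](CCCC)(CCCC)CC=C(C)C | starting material
10 | 2-methoxy-3,6-di(1H-indol-3-yl)-5-(3-methylbut-2-en-1-yl)-1,4-benzoquinone | COC1=C(c2c[nH]c3ccccc23)C(=O)C(CC=C(C)C)=C(c2c[nH]c3ccccc23)C1=O | target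

## Step count and risks

Total step count: 4. Longest linear sequence: 4 steps (1 → 4 → 6 → 8 → 10).

Step 3, the proposed new methanolysis, is the most likely to fail. The donor indolyl groups may make 6 too electron-rich for DMAP to add, or some dimethoxy quinone may form. The fallback uses known chemistry, sets out from 6 and comes back at 8. Aqueous NaOH (2.2 equiv) in THF at 0 to 23 °C replaces one chloride by hydroxide. The product forms as the anion of a vinylogous carboxylic acid, whose negative charge slows attack at the second C–Cl enough for the reaction to be stopped at the mono stage, and acidification gives 2-chloro-5-hydroxy-3,6-di(1H-indol-3-yl)-1,4-benzoquinone F1. Heating F1 in MeOH with catalytic HCl (65 °C) then methylates the acidic hydroxyl by vinylogous Fischer esterification, the way 2-hydroxy-1,4-naphthoquinone is converted into its methyl ether, and gives 8.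

Step 4 is the second risk. Oxidative addition at the hindered, donor-flanked C–Cl may be slow, and prenyl transfer can give some of the reverse-prenyl (1,1-dimethylallyl) isomer. The fallback sets out from 8 and comes back at 10. A Stille coupling with allyltributylstannane (Pd(PPh3)4, CuI, dioxane, 80 °C) transfers the smaller allyl group, which has no regiochemical ambiguity, and gives 2-allyl-5-methoxy-3,6-di(1H-indol-3-yl)-1,4-benzoquinone F2. Olefin cross-metathesis of F2 with excess 2-methylbut-2-ene (second-generation Grubbs catalyst RuCl2(=CHPh)(PCy3)(H2IMes), 5 mol%, CH2Cl2, 40 °C) then converts the terminal alkene into the trisubstituted prenyl olefin of 10.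

Step 2 is the third risk. The indolyl group makes quinone 4 a weaker acceptor than 1, so the second addition may stall, and the acid can oligomerise indole in the meantime. The fallback needs no oxidant and replaces the acid-promoted additions altogether; it sets out from 2 and comes back at 6, with commercial chloranil (tetrachloro-1,4-benzoquinone) taking the place of 1 and 4. With Cs2CO3 in MeCN at 23 °C, indole C-3 displaces chloride by addition–elimination to give 2,3,5-trichloro-6-(1H-indol-3-yl)-1,4-benzoquinone F3. The indolyl donor deactivates the chlorides at C-2 and C-5, so a second equivalent of 2 substitutes at C-3, para to the first indole, and gives 6.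

Further compounds
F1 | step 3 | 2-chloro-5-hydroxy-3,6-di(1H-indol-3-yl)-1,4-benzoquinone | OC1=C(c2c[nH]c3ccccc23)C(=O)C(Cl)=C(c2c[nH]c3ccccc23)C1=O
F2 | step 4 | 2-allyl-5-methoxy-3,6-di(1H-indol-3-yl)-1,4-benzoquinone | COC1=C(c2c[nH]c3ccccc23)C(=O)C(CC=C)=C(c2c[nH]c3ccccc23)C1=O
F3 | step 2 | 2,3,5-trichloro-6-(1H-indol-3-yl)-1,4-benzoquinone | O=C1C(Cl)=C(Cl)C(=O)C(Cl)=C1c1c[nH]c2ccccc12
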